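## Analysis of the target

The target is a 3,3,5,5-tetrasubstituted 1,2-dioxolane (ring atoms O1–O2–C3–C4–C5). C3 carries a methyl group and the acetic acid arm C1'H2–C2'O2H; C5 carries a methyl group and the chain C6–C17, which is methyl-branched at C7, has E double bonds at C12=C13 and C16=C17 and ends in a phenyl group on C17. There are three stereocentres, C3 (S), C5 (R) and C7 (R). C3 and C5 are fully substituted peroxy carbons, 1,3-related across the ring with their methyl groups trans (the acid arm is cis to the C5 methyl and trans to C6). C7 is a tertiary C–H centre 1,3 to C5 with no ring to relay stereochemical information. Sensitive groups are the O–O bond (no hydrogenation, dissolving or low-valent metals, hard carbanions at higher temperature, and no radical β to the peroxide), the acid-sensitive styrene and skipped 1,5-diene, and the β-peroxy acid, which can open by retro-oxa-Michael reaction under forcing base. The main difficulty is that at both C3 and C5 the two carbon substituents are a methyl and a CH2 group, so any ring closure that relies on the ring or on C7 to tell them apart is poorly diastereoselective, and tertiary C–OO bonds of defined configuration are not available from ordinary asymmetric oxidation. The feature the route is built on: along the backbone each peroxy carbon is followed, one CH2 later, by an oxygen-bearing carbon, C5–C4–C3(O2) and C3–C1'–C2'(O)OH, and each of C3 and C5 bears exactly one methyl group. Ring O1–O2–C3–C4–C5 can therefore be read as a peroxide unit inserted by two backside displacements into two 2-alkyl-2-methyloxetanes laid head to tail (O–C5–C4–C3 and O–C3–C1'–C2'), each of which is a methyl ketone plus two methylene groups.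

## Retrosynthetic reasoning

24 to 23. The carboxylic acid is taken back to the primary alcohol 23. The C3 arm is then the 2-hydroxyethyl group that an opened oxetane leaves behind, so no carbon–carbon bond has to be made at the quaternary C3 once the peroxide exists.

23 to 22 and 5. The C12=C13 bond is cut (E-selective olefination of aldehyde 22 with sulfone 5). This is the one disconnection that removes the whole acid-labile phenyl diene (C13–C17 and the phenyl ring) as one simple fragment. Every acid-promoted peroxide-forming step then sees only the monosubstituted alkene of 20, which is the latent C12 aldehyde (22 from 20 by ozonolysis).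

20 to 19 (from 18). The O2–C3 bond is cut. In the forward sense the C5 hydroperoxide of 19 attacks the tertiary oxetane carbon C3 from the back. This closes the dioxolane, fixes C3 by inversion of a centre that was set under catalyst control, and releases the two-carbon arm. Cutting C3–C1' (a nucleophile adding to a ring cation) or reading O2–C3 as a conjugate addition would leave C3 to the weak methyl/CH2 bias at C5.

18 to 16. The two oxetane methylene carbons (C1' and C2') are removed, which leaves methyl ketone 16 with the C3 carbonyl and the C3 methyl in place. The forward reaction is a catalyst-controlled double methylene transfer that must distinguish the methyl face from the C4 face of the ketone.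

16 to 12. C3 of 16 is the former oxetane CH2–O carbon of 11. Going back, the ketone becomes a secondary alcohol (15), the C3–CH3 bond is cut to aldehyde 14, and 14 comes from alcohol 13, the peroxyketal-protected form of 12. These are the only steps in which a carbanion meets the peroxide, hence the protection.

12 to 11. The O1–C5 bond is cut: intermolecular perhydrolysis of oxetane 11 at its tertiary carbon with inversion. C4 and C3 of the target are the two methylene carbons of this first oxetane.

11 to 9. The same double methylene transfer, now onto methyl ketone 9, which already holds C5 with its methyl group and the C7 stereocentre.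

9 to 8 to 6. The C7–CH3 bond is cut (asymmetric conjugate addition of a methyl nucleophile to enone 8). The C5–C7 enone unit comes from aldehyde 7, made in the flask from alcohol 6.

5 to 1. Sulfone 5 is traced through sulfide 4 and alcohol 3 to ester 2, whose E styrene (C16=C17) arises from a [3,3] rearrangement of allylic alcohol 1.

## Alternatives that were turned down

Alternative 1: the textbook route. O1–C5 is cut as a Markovnikov hydroperoxidation and O2–C3 as an intramolecular peroxy-Michael addition. Forward: Mukaiyama–Isayama hydroperoxysilylation [Co(acac)2, O2, Et3SiH] of the 1,1-disubstituted alkene of dienoate A1, then desilylation and base-mediated 5-exo conjugate addition to give ester A2. Turned down because C5 is formed through a planar tertiary radical that cannot feel C7, and the Michael closure onto a β-methyl enoate distinguishes methyl from CH2 poorly and is reversible. A2 would be a mixture of up to four ring diastereomers that differ only at quaternary carbons, and the hydrogen-atom-transfer conditions would also attack the styrene. The three steps from A1 buy no stereocontrol.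

Alternative 2: convergent [3+2] annulation, cutting C4–C5 and O2–C3 together. Forward: ionisation of silylperoxy ketal A3 (from ketone 9) with SnCl4 to a peroxycarbenium ion, attack by the 1,1-disubstituted alkene A4, and capture of the resulting tertiary cation by the silylperoxy oxygen to give dioxolane A5. It joins two fragments at a quaternary carbon in two steps from 9. It was turned down because both new stereocentres arise from planar cations (C5 with only the remote C7 to bias it, C3 with only methyl versus CH2), so A5 would again be about four isomers, and the terminal alkene of A3 competes as a nucleophile.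

Alternative 3: hidden C2 symmetry. With the chain removed the trans-dimethyl core has a C2 axis through C4 and the O1–O2 midpoint, so both C–O bonds could be cut at once. Forward: the C2-symmetric bis-oxetane A6 and hydrogen peroxide give diol A7 by one intermolecular and one intramolecular inversion in a single flask; the two arms of A7 are homotopic. Turned down because one arm of A7 must then become the C6–C17 chain, so C7 would have to be created after the peroxide is in place. That needs an asymmetric methyl-bearing C–C bond formation without hydrogenation, aluminium reagents or cuprates. A6 itself needs a skipped diene-diol and a double asymmetric epoxidation, and the statistical monofunctionalisation of A7 adds losses. The estimate is well over twenty steps.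

Key step: step 14

Assumption: the (S)-configured LaLi3 tris(binaphtholate) catalyst is taken to give the (S)-2-alkyl-2-methyloxirane from a methyl ketone and the named Josiphos antipode the (R)-β-methyl ketone; if either sense is the reverse, the antipodal ligand is used and nothing else changes.

## Route

Step 1
Reactants: 1 1-phenylprop-2-en-1-ol (racemic)
Product: 2 ethyl (4E)-5-phenylpent-4-enoate
Conditions: MeC(OEt)3 (5 equiv), EtCO2H (5 mol %), 140 °C, EtOH distilled off
Reagents that add atoms: triethyl orthoacetate, CC(OCC)(OCC)OCC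
Why: Johnson–Claisen rearrangement; the chair transition state with equatorial phenyl should give the E styrene, and the stereocentre of 1 is destroyed, so the racemate suffices.

Step 2
Reactants: 2 ethyl (4E)-5-phenylpent-4-enoate
Product: 3 (4E)-5-phenylpent-4-en-1-ol
Conditions: LiAlH4, THF, 0 °C; aqueous NaOH work-up
Reagents that add atoms: none
Why: Hydride reduction of the ester; the unactivated styrene is not touched.

Step 3
Reactants: 3 (4E)-5-phenylpent-4-en-1-ol
Product: 4 1-phenyl-5-{[(4E)-5-phenylpent-4-en-1-yl]sulfanyl}-1H-tetrazole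
Conditions: 1-phenyl-1H-tetrazole-5-thiol, PPh3, DIAD, THF, 0 °C to rt
Reagents that add atoms: 1-phenyl-1H-tetrazole-5-thiol, SC1=NN=NN1c1ccccc1
Why: Mitsunobu thioetherification of a primary alcohol with an acidic heteroaryl thiol.

Step 4
Reactants: 4 1-phenyl-5-{[(4E)-5-phenylpent-4-en-1-yl]sulfanyl}-1H-tetrazole
Product: 5 1-phenyl-5-{[(4E)-5-phenylpent-4-en-1-yl]sulfonyl}-1H-tetrazole
Conditions: (NH4)6Mo7O24·4H2O (10 mol %), 30% aq. H2O2, EtOH, 0 °C to rt
Reagents that add atoms: hydrogen peroxide, OO
Why: Molybdate-catalysed oxidation of sulfide to sulfone; the nucleophilic sulfur should react far faster than the styrene.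

Step 5
Reactants: 6 hept-6-en-1-ol
Product: 8 (3E)-deca-3,9-dien-2-one, via hept-6-enal 7 (not isolated)
Conditions: IBX (1.5 equiv), Ph3P=CHC(O)CH3 (1.3 equiv), DMSO, rt
Reagents that add atoms: 1-(triphenylphosphoranylidene)propan-2-one, CC(=O)C=P(c1ccccc1)(c1ccccc1)c1ccccc1
Why: Tandem IBX oxidation and Wittig olefination; the stabilised ylide traps the aldehyde as formed and should give the E enone.

Step 6
Reactants: 8 (3E)-deca-3,9-dien-2-one
Product: 9 (4R)-4-methyldec-9-en-2-one
Conditions: MeMgBr (1.2 equiv), CuBr·SMe2 (5 mol %), (R)-1-[(SP)-2-(diphenylphosphino)ferrocenyl]ethyldicyclohexylphosphine (6 mol %), tBuOMe, −75 °C; then MeOH, aq. NH4Cl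
Reagents that add atoms: methylmagnesium bromide, C[Mg]Br
Why: Copper-catalysed asymmetric conjugate addition of a Grignard reagent to an acyclic enone; the ferrocenyl diphosphine copper complex selects the enone face and sets C7 as R, and the terminal alkene is inert.

Step 7
Reactants: 9 (4R)-4-methyldec-9-en-2-one
Product: 11 (2S)-2-methyl-2-[(2R)-2-methyloct-7-en-1-yl]oxetane, via epoxide 10 (not isolated)
Conditions: Me3S(O)I/NaH (ylide, 1.2 equiv), LaLi3[(S)-1,1'-bi-2-naphtholate]3 (5 mol %), [2,4,6-(MeO)3C6H2]3P=O (5 mol %), 5 Å MS, THF, rt; then further ylide (1.5 equiv), catalyst raised to 20 mol %, 45 °C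
Reagents that add atoms: dimethylsulfoxonium methylide, C[S+](C)(=O)[CH2-]
Why: Catalytic asymmetric Corey–Chaykovsky epoxidation of a methyl ketone, then ylide ring expansion in the same flask (attack at the epoxide CH2 and 4-exo-tet closure, tertiary C–O bond untouched); the catalyst tells CH3 from the larger alkyl group and the second catalyst-controlled stage should enrich the major enantiomer, fixing the future C5 as the (S)-oxetane carbon under reagent control.

Step 8
Reactants: 11 (2S)-2-methyl-2-[(2R)-2-methyloct-7-en-1-yl]oxetane
Product: 12 (3R,5R)-3-hydroperoxy-3,5-dimethylundec-10-en-1-ol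
Conditions: anhydrous H2O2 in Et2O (10 equiv), Me3SiOTf (0.2 equiv), Et2O, −78 to −20 °C
Reagents that add atoms: hydrogen peroxide, OO
Why: Lewis acid-promoted perhydrolysis of a 2,2-dialkyloxetane; hydrogen peroxide attacks the activated tertiary carbon from the back (borderline SN2), so C5 should be inverted to R while the released hydroxyethyl group carries C4 and C3; the excess of peroxide suppresses dialkyl peroxide formation and the monosubstituted alkene is not protonated.

Step 9
Reactants: 12 (3R,5R)-3-hydroperoxy-3,5-dimethylundec-10-en-1-ol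
Product: 13 (3R,5R)-3-[(2-methoxypropan-2-yl)peroxy]-3,5-dimethylundec-10-en-1-ol
Conditions: 2-methoxypropene (1.2 equiv), PPTS (2 mol %), CH2Cl2, 0 °C
Reagents that add atoms: 2-methoxypropene, COC(C)=C
Why: Acid-catalysed monoperoxyketal formation; the hydroperoxide is the more acidic and more nucleophilic (alpha effect) hydroxyl, and any mixed ketal on the primary alcohol is far more labile and should be lost on the slightly acidic work-up.

Step 10
Reactants: 13 (3R,5R)-3-[(2-methoxypropan-2-yl)peroxy]-3,5-dimethylundec-10-en-1-ol
Product: 14 (3R,5R)-3-[(2-methoxypropan-2-yl)peroxy]-3,5-dimethylundec-10-enal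
Conditions: Dess–Martin periodinane, NaHCO3, CH2Cl2, 0 °C to rt
Reagents that add atoms: none
Why: Dess–Martin oxidation; the buffered neutral medium leaves the peroxyketal intact and avoids β-elimination of the peroxide from the aldehyde.

Step 11
Reactants: 14 (3R,5R)-3-[(2-methoxypropan-2-yl)peroxy]-3,5-dimethylundec-10-enal
Product: 15 (4R,6R)-4-[(2-methoxypropan-2-yl)peroxy]-4,6-dimethyldodec-11-en-2-ol (both C2 epimers)
Conditions: MeMgBr (1.1 equiv), THF, −78 °C; aq. NH4Cl
Reagents that add atoms: methylmagnesium bromide, C[Mg]Br
Why: Grignard 1,2-addition; at −78 °C addition to the aldehyde should be much faster than attack on the hindered tertiary peroxyketal O–O bond, and the carbinol epimers converge in step 12.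

Step 12
Reactants: 15 (4R,6R)-4-[(2-methoxypropan-2-yl)peroxy]-4,6-dimethyldodec-11-en-2-ol
Product: 16 (4R,6R)-4-[(2-methoxypropan-2-yl)peroxy]-4,6-dimethyldodec-11-en-2-one
Conditions: Dess–Martin periodinane, NaHCO3, CH2Cl2, 0 °C to rt
Reagents that add atoms: none
Why: Dess–Martin oxidation to the methyl ketone that carries the C3 carbonyl and the C3 methyl group.

Step 13
Reactants: 16 (4R,6R)-4-[(2-methoxypropan-2-yl)peroxy]-4,6-dimethyldodec-11-en-2-one
Product: 18 (2S)-2-{(2R,4R)-2-[(2-methoxypropan-2-yl)peroxy]-2,4-dimethyldec-9-en-1-yl}-2-methyloxetane, via epoxide 17 (not isolated)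
Conditions: Me3S(O)I/NaH (ylide, 1.2 equiv), LaLi3[(R)-1,1'-bi-2-naphtholate]3 (5 mol %), [2,4,6-(MeO)3C6H2]3P=O (5 mol %), 5 Å MS, THF, rt; then further ylide (1.5 equiv), catalyst raised to 20 mol %, 45 °C
Reagents that add atoms: dimethylsulfoxonium methylide, C[S+](C)(=O)[CH2-]
Why: The same catalytic asymmetric methylene transfer and ring expansion as step 7, on a methyl ketone whose large substituent is the neopentyl-type C4 methylene; the antipodal catalyst is needed because the oxetane oxygen must sit on the face that, after inversion in step 14, gives the C3 configuration of the target, and epoxidation at room temperature is expected to outrun enolisation toward C4 and loss of the base-stable peroxyketal.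

Step 14
Reactants: 18 (2S)-2-{(2R,4R)-2-[(2-methoxypropan-2-yl)peroxy]-2,4-dimethyldec-9-en-1-yl}-2-methyloxetane
Product: 20 2-{(3R,5R)-3,5-dimethyl-5-[(2R)-2-methyloct-7-en-1-yl]-1,2-dioxolan-3-yl}ethan-1-ol, via hydroperoxy oxetane 19 (not isolated)
Conditions: AcOH–THF–H2O (4:2:1), rt; after drying, Me3SiOTf (0.1 equiv), CH2Cl2, −78 to 0 °C
Reagents that add atoms: none
Why: Aqueous acetic acid hydrolyses the monoperoxyketal to hydroperoxide 19; the silyl triflate (or the triflic acid it releases) then activates the oxetane oxygen, and the terminal oxygen of the C5 hydroperoxide attacks the tertiary oxetane carbon C3 from the back while the C3–O bond of the oxetane breaks. The closest known reaction type is the Lewis acid-promoted 5-exo cyclisation of hydroperoxides onto 2,2-disubstituted oxetanes, the intramolecular counterpart of step 8. The 1,2-dioxolane closes in the 5-exo-tet mode (O–O–C5–C4–C3); the alternative attack at the oxetane CH2 would be a 7-endo process at a primary carbon that cannot carry positive charge. C3 is set by inversion of the (S)-oxetane carbon installed under catalyst control in step 13, and C5 and C7 are spectators. The step needs inversion to beat ionisation: the quaternary C5 holds the hydroperoxide next to C3 (Thorpe–Ingold effect), the hydroperoxide is an alpha-effect nucleophile, and low temperature in a non-ionising solvent should keep bond breaking and bond making coupled. The departing oxetane oxygen becomes the hydroxyl of the two-carbon arm, so the event that closes the ring and fixes the second quaternary centre also delivers the acetic acid side chain in masked form. The terminal alkene and the dialkyl peroxide product should be inert to the catalytic acid at these temperatures.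

Step 15
Reactants: 20 2-{(3R,5R)-3,5-dimethyl-5-[(2R)-2-methyloct-7-en-1-yl]-1,2-dioxolan-3-yl}ethan-1-ol
Product: 22 (6R)-7-[(3R,5R)-5-(2-hydroxyethyl)-3,5-dimethyl-1,2-dioxolan-3-yl]-6-methylheptanal, via methoxy hydroperoxide 21 (not isolated)
Conditions: O3, CH2Cl2–MeOH (5:1), −78 °C; then Me2S, −78 °C to rt
Reagents that add atoms: ozone, [O-][O+]=O
Why: Ozonolysis of the terminal alkene with reductive work-up; ozone does not attack the dialkyl peroxide or the alcohol, and dimethyl sulfide reduces the methoxy hydroperoxide but should be too weak to reduce the hindered dioxolane.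

Step 16
Reactants: 22 (6R)-7-[(3R,5R)-5-(2-hydroxyethyl)-3,5-dimethyl-1,2-dioxolan-3-yl]-6-methylheptanal; 5 1-phenyl-5-{[(4E)-5-phenylpent-4-en-1-yl]sulfonyl}-1H-tetrazole
Product: 23 2-{(3R,5R)-3,5-dimethyl-5-[(2R,7E,11E)-2-methyl-12-phenyldodeca-7,11-dien-1-yl]-1,2-dioxolan-3-yl}ethan-1-ol
Conditions: 5 (2.2 equiv), KN(SiMe3)2 (2.1 equiv), DME, −60 °C; then 22, −60 °C to rt
Reagents that add atoms: none
Why: Julia–Kocienski olefination: the metalated phenyltetrazolyl sulfone adds to the aldehyde and Smiles rearrangement with loss of SO2 and tetrazolone should give the E alkene (potassium counter-ion, DME); one equivalent of anion is spent on the free hydroxyl, and the dioxolane has no hydrogen on C3 or C5, so base-induced Kornblum–DeLaMare cleavage is impossible.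

Step 17
Reactants: 23 2-{(3R,5R)-3,5-dimethyl-5-[(2R,7E,11E)-2-methyl-12-phenyldodeca-7,11-dien-1-yl]-1,2-dioxolan-3-yl}ethan-1-ol
Product: 24 2-{(3S,5R)-3,5-dimethyl-5-[(2R,7E,11E)-2-methyl-12-phenyldodeca-7,11-dien-1-yl]-1,2-dioxolan-3-yl}acetic acid (CNP0204107.3)
Conditions: TEMPO (0.2 equiv), PhI(OAc)2 (2.5 equiv), MeCN–H2O (1:1), rt
Reagents that add atoms: water, O
Why: Oxoammonium-mediated oxidation of the primary alcohol through the aldehyde hydrate to the acid under metal-free, non-basic conditions that leave the peroxide, the diene and the styrene alone; no stereocentre is touched (the C3 descriptor changes from R to S only because the arm gains CIP priority).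

## Compound list

1 | 1-phenylprop-2-en-1-ol (racemic) | C=CC(O)c1ccccc1 | starting material
2 | ethyl (4E)-5-phenylpent-4-enoate | CCOC(=O)CC/C=C/c1ccccc1 | intermediate
3 | (4E)-5-phenylpent-4-en-1-ol | OCCC/C=C/c1ccccc1 | intermediate
4 | 1-phenyl-5-{[(4E)-5-phenylpent-4-en-1-yl]sulfanyl}-1H-tetrazole | c1ccccc1/C=C/CCCSC1=NN=NN1c1ccccc1 | intermediate
5 | 1-phenyl-5-{[(4E)-5-phenylpent-4-en-1-yl]sulfonyl}-1H-tetrazole | c1ccccc1/C=C/CCCS(=O)(=O)C1=NN=NN1c1ccccc1 | intermediate
6 | hept-6-en-1-ol | OCCCCCC=C | starting material
7 | hept-6-enal | O=CCCCCC=C | intermediate (not isolated)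
8 | (3E)-deca-3,9-dien-2-one | CC(=O)/C=C/CCCCC=C | intermediate
9 | (4R)-4-methyldec-9-en-2-one | CC(=O)C[C@H](C)CCCCC=C | intermediate
10 | (2S)-2-methyl-2-[(2R)-2-methyloct-7-en-1-yl]oxirane | C[C@H](CCCCC=C)C[C@@]1(C)CO1 | intermediate (not isolated)
11 | (2S)-2-methyl-2-[(2R)-2-methyloct-7-en-1-yl]oxetane | C[C@H](CCCCC=C)C[C@@]1(C)CCO1 | intermediate
12 | (3R,5R)-3-hydroperoxy-3,5-dimethylundec-10-en-1-ol | C[C@H](CCCCC=C)C[C@](OO)(C)CCO | intermediate
13 | (3R,5R)-3-[(2-methoxypropan-2-yl)peroxy]-3,5-dimethylundec-10-en-1-ol | C[C@H](CCCCC=C)C[C@](OOC(C)(C)OC)(C)CCO | intermediate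
14 | (3R,5R)-3-[(2-methoxypropan-2-yl)peroxy]-3,5-dimethylundec-10-enal | C[C@H](CCCCC=C)C[C@](OOC(C)(C)OC)(C)CC=O | intermediate
15 | (4R,6R)-4-[(2-methoxypropan-2-yl)peroxy]-4,6-dimethyldodec-11-en-2-ol (both C2 epimers) | C[C@H](CCCCC=C)C[C@](OOC(C)(C)OC)(C)CC(C)O | intermediate
16 | (4R,6R)-4-[(2-methoxypropan-2-yl)peroxy]-4,6-dimethyldodec-11-en-2-one | C[C@H](CCCCC=C)C[C@](OOC(C)(C)OC)(C)CC(C)=O | intermediate
17 | (2R)-2-{(2R,4R)-2-[(2-methoxypropan-2-yl)peroxy]-2,4-dimethyldec-9-en-1-yl}-2-methyloxirane | C[C@H](CCCCC=C)C[C@](OOC(C)(C)OC)(C)C[C@]1(C)CO1 | intermediate (not isolated)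
18 | (2S)-2-{(2R,4R)-2-[(2-methoxypropan-2-yl)peroxy]-2,4-dimethyldec-9-en-1-yl}-2-methyloxetane | C[C@H](CCCCC=C)C[C@](OOC(C)(C)OC)(C)C[C@]1(C)CCO1 | intermediate
19 | (2S)-2-[(2R,4R)-2-hydroperoxy-2,4-dimethyldec-9-en-1-yl]-2-methyloxetane | C[C@H](CCCCC=C)C[C@](OO)(C)C[C@]1(C)CCO1 | intermediate (not isolated)
20 | 2-{(3R,5R)-3,5-dimethyl-5-[(2R)-2-methyloct-7-en-1-yl]-1,2-dioxolan-3-yl}ethan-1-ol | C[C@H](CCCCC=C)C[C@]1(C)C[C@@](C)(CCO)OO1 | intermediate
21 | 2-{(3R,5R)-5-[(2R)-7-hydroperoxy-7-methoxy-2-methylheptyl]-3,5-dimethyl-1,2-dioxolan-3-yl}ethan-1-ol (both C7 epimers) | C[C@H](CCCCC(OC)OO)C[C@]1(C)C[C@@](C)(CCO)OO1 | intermediate (not isolated)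
22 | (6R)-7-[(3R,5R)-5-(2-hydroxyethyl)-3,5-dimethyl-1,2-dioxolan-3-yl]-6-methylheptanal | C[C@H](CCCCC=O)C[C@]1(C)C[C@@](C)(CCO)OO1 | intermediate
23 | 2-{(3R,5R)-3,5-dimethyl-5-[(2R,7E,11E)-2-methyl-12-phenyldodeca-7,11-dien-1-yl]-1,2-dioxolan-3-yl}ethan-1-ol | C[C@H](CCCC/C=C/CC/C=C/c1ccccc1)C[C@]1(C)C[C@@](C)(CCO)OO1 | intermediate
24 | 2-{(3S,5R)-3,5-dimethyl-5-[(2R,7E,11E)-2-methyl-12-phenyldodeca-7,11-dien-1-yl]-1,2-dioxolan-3-yl}acetic acid | C[C@H](CCCC/C=C/CC/C=C/c1ccccc1)C[C@]1(C)C[C@@](C)(CC(=O)O)OO1 | target

## Step count and least certain steps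

Total step count: 17. Longest linear sequence: 13 (steps 5 to 17, from hept-6-en-1-ol); the sulfone branch (steps 1 to 4) joins at step 16.

Step 14 (key step). Most likely to go wrong: ionisation of the activated oxetane to the tertiary C3 cation before the hydroperoxide arrives (loss of stereospecificity), acid-induced fragmentation of the tertiary hydroperoxide, or hydrolytic opening of the oxetane during the unmasking. Fallback, setting out from 16 and returning at 20: 16 is treated with TsOH in MeOH, which removes the peroxyketal and ketalises the ring to give (5R)-3-methoxy-3,5-dimethyl-5-[(2R)-2-methyloct-7-en-1-yl]-1,2-dioxolane F1 as both C3 epimers. TiCl4 in CH2Cl2 at −78 °C ionises F1 at C3, and the tert-butyldimethylsilyl ketene acetal of methyl acetate should add to the planar cation anti to the larger C5 substituent, giving methyl 2-{(3S,5R)-3,5-dimethyl-5-[(2R)-2-methyloct-7-en-1-yl]-1,2-dioxolan-3-yl}acetate F2 after removal of the C3 epimer. LiBH4 in THF at 0 °C reduces F2 to 20. C3 then rests on substrate control only, which is why this is the fallback and not the route.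

Step 13. Most likely to go wrong: enolisation of 16 toward C4 with β-elimination of the peroxyketal, and stalling of the second, ring-expanding methylene transfer at the neopentyl-type CH2 of epoxide 17. Fallback, setting out from 16, using 17 in isolated form and returning at 20: the reaction is stopped after the room-temperature methylene transfer and 17 is isolated. Unmasking (AcOH–THF–H2O) and Me3SiOTf-promoted 5-exo opening of the epoxide at its tertiary carbon, with inversion, give {(3S,5R)-3,5-dimethyl-5-[(2R)-2-methyloct-7-en-1-yl]-1,2-dioxolan-3-yl}methanol F3. Dess–Martin oxidation gives (3S,5R)-3,5-dimethyl-5-[(2R)-2-methyloct-7-en-1-yl]-1,2-dioxolane-3-carbaldehyde F4, and Wittig reaction with Ph3P=CHOMe gives (3S,5R)-3-(2-methoxyethenyl)-3,5-dimethyl-5-[(2R)-2-methyloct-7-en-1-yl]-1,2-dioxolane F5. Hydrolysis with dilute HCl in THF gives 2-{(3S,5R)-3,5-dimethyl-5-[(2R)-2-methyloct-7-en-1-yl]-1,2-dioxolan-3-yl}acetaldehyde F6, and NaBH4 reduces F6 to 20.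

Step 7. Most likely to go wrong: insufficient discrimination between the methyl group and the β-branched CH2 group of a dialkyl ketone, which would give C5 epimers that are carried through the whole sequence. Fallback, setting out from 9 and returning at 11: Horner–Wadsworth–Emmons reaction of 9 with triethyl phosphonoacetate and NaH gives ethyl (2E,5R)-3,5-dimethylundeca-2,10-dienoate F7 (E isomer separated). iBu2AlH gives (2E,5R)-3,5-dimethylundeca-2,10-dien-1-ol F8. Sharpless asymmetric epoxidation [Ti(OiPr)4, L-(+)-diethyl tartrate, tBuOOH] gives {(2S,3S)-3-methyl-3-[(2R)-2-methyloct-7-en-1-yl]oxiran-2-yl}methanol F9. NaAlH2(OCH2CH2OMe)2 opens F9 at C2 to give (3S,5R)-3,5-dimethylundec-10-ene-1,3-diol F10. Selective tosylation of the primary hydroxyl gives (3S,5R)-3-hydroxy-3,5-dimethylundec-10-en-1-yl 4-methylbenzenesulfonate F11, and KOtBu closes oxetane 11 with retention at the tertiary carbon.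

Step 16. Most likely to go wrong: consumption of the sulfone anion by the free hydroxyl and enolisation of the aldehyde, lowering conversion, and incomplete E selectivity. Fallback, setting out from 20 and returning at 23 without step 15: olefin cross-metathesis of 20 with an excess of [(1E)-hexa-1,5-dien-1-yl]benzene F12 (from (E)-cinnamyl chloride and allylmagnesium bromide), catalysed by second-generation Grubbs catalyst RuCl2(=CHPh)(H2IMes)(PCy3) in CH2Cl2 at 40 °C under neutral conditions. The minor Z isomer would be removed on AgNO3-impregnated silica.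

## Further compounds

F1 | step 14 | (5R)-3-methoxy-3,5-dimethyl-5-[(2R)-2-methyloct-7-en-1-yl]-1,2-dioxolane (both C3 epimers) | C[C@H](CCCCC=C)C[C@]1(C)CC(C)(OC)OO1
F2 | step 14 | methyl 2-{(3S,5R)-3,5-dimethyl-5-[(2R)-2-methyloct-7-en-1-yl]-1,2-dioxolan-3-yl}acetate | C[C@H](CCCCC=C)C[C@]1(C)C[C@@](C)(CC(=O)OC)OO1
F3 | step 13 | {(3S,5R)-3,5-dimethyl-5-[(2R)-2-methyloct-7-en-1-yl]-1,2-dioxolan-3-yl}methanol | C[C@H](CCCCC=C)C[C@]1(C)C[C@@](C)(CO)OO1
F4 | step 13 | (3S,5R)-3,5-dimethyl-5-[(2R)-2-methyloct-7-en-1-yl]-1,2-dioxolane-3-carbaldehyde | C[C@H](CCCCC=C)C[C@]1(C)C[C@@](C)(C=O)OO1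
F5 | step 13 | (3S,5R)-3-(2-methoxyethenyl)-3,5-dimethyl-5-[(2R)-2-methyloct-7-en-1-yl]-1,2-dioxolane (E/Z mixture) | C[C@H](CCCCC=C)C[C@]1(C)C[C@@](C)(C=COC)OO1
F6 | step 13 | 2-{(3S,5R)-3,5-dimethyl-5-[(2R)-2-methyloct-7-en-1-yl]-1,2-dioxolan-3-yl}acetaldehyde | C[C@H](CCCCC=C)C[C@]1(C)C[C@@](C)(CC=O)OO1
F7 | step 7 | ethyl (2E,5R)-3,5-dimethylundeca-2,10-dienoate | CCOC(=O)/C=C(\C)C[C@H](C)CCCCC=C
F8 | step 7 | (2E,5R)-3,5-dimethylundeca-2,10-dien-1-ol | OC/C=C(\C)C[C@H](C)CCCCC=C
F9 | step 7 | {(2S,3S)-3-methyl-3-[(2R)-2-methyloct-7-en-1-yl]oxiran-2-yl}methanol | C[C@H](CCCCC=C)C[C@@]1(C)[C@H](CO)O1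
F10 | step 7 | (3S,5R)-3,5-dimethylundec-10-ene-1,3-diol | C[C@H](CCCCC=C)C[C@@](O)(C)CCO
F11 | step 7 | (3S,5R)-3-hydroxy-3,5-dimethylundec-10-en-1-yl 4-methylbenzenesulfonate | C[C@H](CCCCC=C)C[C@@](O)(C)CCOS(=O)(=O)c1ccc(C)cc1
F12 | step 16 | [(1E)-hexa-1,5-dien-1-yl]benzene | C=CCC/C=C/c1ccccc1
A1 | alternative 1 | ethyl (2E,7R)-12-[(tert-butyldiphenylsilyl)oxy]-3,7-dimethyl-5-methylidenedodec-2-enoate | CCOC(=O)/C=C(\C)CC(=C)C[C@H](C)CCCCCO[Si](c1ccccc1)(c1ccccc1)C(C)(C)C
A2 | alternative 1 | ethyl 2-{5-[(2R)-7-[(tert-butyldiphenylsilyl)oxy]-2-methylheptyl]-3,5-dimethyl-1,2-dioxolan-3-yl}acetate (four ring diastereomers) | CCOC(=O)CC1(C)CC(C)(C[C@H](C)CCCCCO[Si](c2ccccc2)(c2ccccc2)C(C)(C)C)OO1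
A3 | alternative 2 | triethyl{[(4R)-2-methoxy-4-methyldec-9-en-2-yl]peroxy}silane | CC[Si](CC)(CC)OOC(C)(OC)C[C@H](C)CCCCC=C
A4 | alternative 2 | 3-methylbut-3-en-1-yl acetate | CC(=C)CCOC(C)=O
A5 | alternative 2 | 2-{3,5-dimethyl-5-[(2R)-2-methyloct-7-en-1-yl]-1,2-dioxolan-3-yl}ethyl acetate (four ring diastereomers) | CC(=O)OCCC1(C)CC(C)(C[C@H](C)CCCCC=C)OO1
A6 | alternative 3 | (2S,2'S)-2,2'-methylenebis(2-methyloxetane) | C[C@]1(CCO1)C[C@]2(C)CCO2
A7 | alternative 3 | 2,2'-[(3R,5R)-3,5-dimethyl-1,2-dioxolane-3,5-diyl]di(ethan-1-ol) | OCC[C@]1(C)C[C@@](C)(CCO)OO1
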